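**Assumption:** compounds 1, 10, 17 and 18 are bought ((R)-α-ionone in natural-grade ee); carotenoid locants are used with the epoxide end unprimed and the ε end primed.

## Retrosynthetic overview

1. Target 24 ⇐ MnO2 oxidation of the C8 carbinol 23 ⇐ C8–C9 bond from an alkenylzinc (hydrozirconation of C29 polyenyne 20) and β,γ-epoxy aldehyde 9.
2. 20 ⇐ Wittig (C11'=C12') of ε-C15 phosphonium salt 16 with C14 ynenal 19; 19 ⇐ C10 dialdehyde 17 + butynyl ylide; 16 ⇐ (R)-α-ionone 10 by HWE, allylic C–H oxidation and reduction.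
3. 9 ⇐ one-carbon homologation (methylenation, hydroboration, oxidation) of epoxy aldehyde 6.
4. 6 ⇐ one-pot aldol condensation / nucleophilic epoxidation of the acyclic keto aldehyde (lactol 4); 4 ⇐ proline aldol of acetone with 3,3-dimethylpentanedial.
5. Ring order: the carbocycle of the epoxide end and then its oxirane are closed in the same flask (step 3); the ε-ring is carried in from 10.

## Route

**Step 1**
Reactants: 1 3,3-dimethylpentane-1,5-diol
Product: 2 3,3-dimethylpentanedial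
Conditions: (COCl)2, DMSO, CH2Cl2, −78 °C; Et3N, → 0 °C; used crude
Reagents that add atoms: none
Why: Swern oxidation activates both primary alcohols at −78 °C, which avoids the lactol/lactone formation that stepwise oxidants give with 1,5-diols.

**Step 2**
Reactants: 2 3,3-dimethylpentanedial; 3 acetone
Product: 4 (6S)-4,4-dimethyl-6-(2-oxopropyl)oxan-2-ol (lactol of (5S)-5-hydroxy-3,3-dimethyl-7-oxooctanal)
Conditions: L-proline (20 mol %), acetone/CHCl3 1:4, 23 °C, 48 h
Reagents that add atoms: none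
Why: Proline-catalysed direct aldol reaction (List–Barbas): the acetone enamine attacks the re face of one aldehyde to set C3 as S, and lactol closure shields the second aldehyde from a second aldol (ee, moderate for an α-unbranched aldehyde, can be raised by recrystallising diol 8).

**Step 3**
Reactants: 4 (6S)-4,4-dimethyl-6-(2-oxopropyl)oxan-2-ol
Product: 6 (1S,4S,6R)-4-hydroxy-2,2,6-trimethyl-7-oxabicyclo[4.1.0]heptane-1-carbaldehyde, via hydroxy-β-cyclocitral 5 (not isolated)
Conditions: pyrrolidine (30 mol %), AcOH (30 mol %), CH2Cl2, 23 °C; then MeOH, 35% H2O2, K2CO3, 0 °C (same flask)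
Reagents that add atoms: hydrogen peroxide, OO
Why: Proposed new method: the enamine of the unmasked aldehyde adds 6-enolexo to the methyl ketone and loses water to give the conjugated iminium/enal 5, then hydroperoxide adds axially at C5 trans to the equatorial C3–OH (as in carvone → trans-epoxide) and the enamine closes the oxirane, so the cyclohexene and the epoxide form in one operation with C5/C6 set by C3; closest known reactions are the piperidinium acetate cyclisation of keto aldehydes to 2-methylcycloalkene-1-carbaldehydes and Weitz–Scheffer / iminium-catalysed epoxidation of enals.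

**Step 4**
Reactants: 6 (1S,4S,6R)-4-hydroxy-2,2,6-trimethyl-7-oxabicyclo[4.1.0]heptane-1-carbaldehyde
Product: 7 (1R,3S,6S)-6-ethenyl-1,5,5-trimethyl-7-oxabicyclo[4.1.0]heptan-3-ol
Conditions: Ph3PCH3Br (2.5 equiv), KHMDS, THF, −78 → 0 °C
Reagents that add atoms: methyltriphenylphosphonium bromide, C[P+](c1ccccc1)(c1ccccc1)c1ccccc1.[Br-]
Why: Wittig methylenation of an aldehyde with no α-hydrogen (no enolisation or epimerisation possible); the extra ylide only deprotonates the free hydroxyl.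

**Step 5**
Reactants: 7 (1R,3S,6S)-6-ethenyl-1,5,5-trimethyl-7-oxabicyclo[4.1.0]heptan-3-ol
Product: 8 (1R,3S,6S)-6-(2-hydroxyethyl)-1,5,5-trimethyl-7-oxabicyclo[4.1.0]heptan-3-ol
Conditions: 9-BBN (2.5 equiv), THF, 0 → 23 °C; then NaOH, H2O2, 0 °C
Reagents that add atoms: hydrogen peroxide, OO
Why: Brown hydroboration–oxidation: the dialkylborane places boron on the terminal carbon of the neopentyl-type vinyl group without opening the fully substituted oxirane, and no enol or enolate next to the epoxide is ever formed.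

**Step 6**
Reactants: 8 (1R,3S,6S)-6-(2-hydroxyethyl)-1,5,5-trimethyl-7-oxabicyclo[4.1.0]heptan-3-ol
Product: 9 2-[(1S,4S,6R)-4-hydroxy-2,2,6-trimethyl-7-oxabicyclo[4.1.0]heptan-1-yl]acetaldehyde
Conditions: TEMPO (10 mol %), PhI(OAc)2, NaHCO3, CH2Cl2, 0 → 23 °C
Reagents that add atoms: none
Why: TEMPO/PhI(OAc)2 oxidation is selective for the primary over the secondary alcohol and stops at the aldehyde under buffered, non-basic conditions that spare the β,γ-epoxy aldehyde.

**Step 7**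
Reactants: 10 (R)-α-ionone; 11 triethyl phosphonoacetate
Product: 12 ethyl (2E,4E)-3-methyl-5-[(1R)-2,6,6-trimethylcyclohex-2-en-1-yl]penta-2,4-dienoate
Conditions: NaH, THF, 0 → 23 °C (ketone added to the preformed anion); 2Z isomer removed by chromatography
Reagents that add atoms: none
Why: Horner–Wadsworth–Emmons olefination of the methyl ketone gives mainly the 2E ester, and the weakly basic phosphonate anion does not touch the C6' stereocentre.

**Step 8**
Reactants: 12 ethyl (2E,4E)-3-methyl-5-[(1R)-2,6,6-trimethylcyclohex-2-en-1-yl]penta-2,4-dienoate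
Product: 13 ethyl (2E,4E)-3-methyl-5-[(1R)-2,6,6-trimethyl-4-oxocyclohex-2-en-1-yl]penta-2,4-dienoate
Conditions: Rh2(cap)4 (1 mol %), t-BuOOH (70% aq), ClCH2CH2Cl, 40 °C
Reagents that add atoms: tert-butyl hydroperoxide, CC(C)(C)OO
Why: Rh2(cap)4/TBHP allylic oxidation converts the ring allylic CH2 (C3') into the enone under base-free conditions, which leaves the now acidic C6'–H unepimerised.

**Step 9**
Reactants: 13 ethyl (2E,4E)-3-methyl-5-[(1R)-2,6,6-trimethyl-4-oxocyclohex-2-en-1-yl]penta-2,4-dienoate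
Product: 14 ethyl (2E,4E)-5-[(1R,4R)-4-hydroxy-2,6,6-trimethylcyclohex-2-en-1-yl]-3-methylpenta-2,4-dienoate
Conditions: L-Selectride, THF, −78 °C; aq NH4Cl; minor cis isomer removed by chromatography
Reagents that add atoms: none
Why: 1,2-Reduction of the β,β-disubstituted enone by a bulky hydride, which approaches C3' anti to the pseudoaxial C1' methyl (the face that carries the pseudoaxial side chain), gives the 3',6'-trans alcohol (3'R).

**Step 10**
Reactants: 14 ethyl (2E,4E)-5-[(1R,4R)-4-hydroxy-2,6,6-trimethylcyclohex-2-en-1-yl]-3-methylpenta-2,4-dienoate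
Product: 15 (2E,4E)-5-[(1R,4R)-4-hydroxy-2,6,6-trimethylcyclohex-2-en-1-yl]-3-methylpenta-2,4-dien-1-ol
Conditions: DIBAL-H (3.5 equiv), CH2Cl2, −78 → 0 °C; Rochelle salt
Reagents that add atoms: none
Why: DIBAL-H reduction of the dienoate ester to the primary allylic alcohol without touching the alkenes or the stereocentres.

**Step 11**
Reactants: 15 (2E,4E)-5-[(1R,4R)-4-hydroxy-2,6,6-trimethylcyclohex-2-en-1-yl]-3-methylpenta-2,4-dien-1-ol
Product: 16 [(2E,4E)-5-[(1R,4R)-4-hydroxy-2,6,6-trimethylcyclohex-2-en-1-yl]-3-methylpenta-2,4-dien-1-yl]triphenylphosphonium bromide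
Conditions: PPh3·HBr (1.0 equiv), MeOH, 0 → 23 °C; precipitate from Et2O
Reagents that add atoms: triphenylphosphine hydrobromide, [Br-].[PH+](c1ccccc1)(c1ccccc1)c1ccccc1
Why: Isler-type phosphonium salt formation: the primary pentadienylic alcohol ionises much faster than the secondary ring alcohol and PPh3 traps the cation at the chain terminus with the 2E geometry kept.

**Step 12**
Reactants: 17 (2E,4E,6E)-2,7-dimethylocta-2,4,6-trienedial; 18 (but-2-yn-1-yl)triphenylphosphonium bromide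
Product: 19 (2E,4E,6E,8E)-2,7-dimethyldodeca-2,4,6,8-tetraen-10-ynal
Conditions: 18, NaHMDS, THF, −78 °C, then into 17 (3 equiv), → 0 °C; I2 (cat.), CH2Cl2, 23 °C
Reagents that add atoms: none
Why: Wittig olefination with the propargylic ylide, where excess dialdehyde ensures mono-olefination and catalytic iodine equilibrates the new C11=C12 bond to E.

**Step 13**
Reactants: 16 [(2E,4E)-5-[(1R,4R)-4-hydroxy-2,6,6-trimethylcyclohex-2-en-1-yl]-3-methylpenta-2,4-dien-1-yl]triphenylphosphonium bromide; 19 (2E,4E,6E,8E)-2,7-dimethyldodeca-2,4,6,8-tetraen-10-ynal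
Product: 20 (1R,4R)-3,5,5-trimethyl-4-[(1E,3E,5E,7E,9E,11E,13E)-3,7,12-trimethylheptadeca-1,3,5,7,9,11,13-heptaen-15-yn-1-yl]cyclohex-2-en-1-ol
Conditions: NaOMe, MeOH/CH2Cl2, 0 → 23 °C; I2 (cat.), 23 °C
Reagents that add atoms: none
Why: Standard carotenoid Wittig coupling of a semi-stabilised C15 ylide with an α-methyl polyenal (tolerates the free hydroxyl), followed by iodine-catalysed isomerisation of the new C11'=C12' bond to all-E.

**Step 14**
Reactants: 20 (1R,4R)-3,5,5-trimethyl-4-[(1E,3E,5E,7E,9E,11E,13E)-3,7,12-trimethylheptadeca-1,3,5,7,9,11,13-heptaen-15-yn-1-yl]cyclohex-2-en-1-ol; 9 2-[(1S,4S,6R)-4-hydroxy-2,2,6-trimethyl-7-oxabicyclo[4.1.0]heptan-1-yl]acetaldehyde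
Product: 23 (3S,5R,6S,3'R,6'R)-5,6-epoxy-5,6,7,8-tetrahydro-β,ε-carotene-3,8,3'-triol (both C8 epimers), via alkenylzirconocene 21 (not isolated), via alkenylzinc 22 (not isolated)
Conditions: Cp2Zr(H)Cl (2.2 equiv), THF/CH2Cl2, 23 °C, dark; Me2Zn (3.5 equiv), −65 °C; 9, → 0 °C; aq NH4Cl
Reagents that add atoms: none
Why: Schwartz hydrozirconation adds syn across the 2-alkyne with Zr on the methyl-bearing C9 (giving the 9E geometry), and Zr→Zn transmetalation followed by 1,2-addition of the non-basic alkenylzinc to the aldehyde forms the C8–C9 bond without enolising the β,γ-epoxy aldehyde (excess reagent masks the two hydroxyls as metal alkoxides; C8 configuration is irrelevant).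

**Step 15**
Reactants: 23 (3S,5R,6S,3'R,6'R)-5,6-epoxy-5,6,7,8-tetrahydro-β,ε-carotene-3,8,3'-triol
Product: 24 (3S,5R,6S,3'R,6'R)-5,6-epoxy-3,3'-dihydroxy-5,6,7,8-tetrahydro-β,ε-caroten-8-one
Conditions: activated MnO2 (20 equiv), CH2Cl2, 0 °C, monitored
Reagents that add atoms: none
Why: MnO2 allylic oxidation takes the polyenylic C8 carbinol much faster than the isolated allylic C3'–OH and does not touch the saturated C3–OH, and its neutral conditions spare the base-labile β,γ-epoxy ketone.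

## Compound list

1 | 3,3-dimethylpentane-1,5-diol | OCCC(C)(C)CCO | starting material
2 | 3,3-dimethylpentanedial | O=CCC(C)(C)CC=O | intermediate
3 | acetone | CC(C)=O | starting material
4 | (6S)-4,4-dimethyl-6-(2-oxopropyl)oxan-2-ol (anomer mixture) | CC(=O)C[C@@H]1CC(C)(C)CC(O)O1 | intermediate
5 | (4R)-4-hydroxy-2,6,6-trimethylcyclohex-1-ene-1-carbaldehyde (hydroxy-β-cyclocitral; not isolated) | O=CC1=C(C)C[C@@H](O)CC1(C)C | intermediate
6 | (1S,4S,6R)-4-hydroxy-2,2,6-trimethyl-7-oxabicyclo[4.1.0]heptane-1-carbaldehyde | O=C[C@@]12O[C@]1(C)C[C@@H](O)CC2(C)C | intermediate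
7 | (1R,3S,6S)-6-ethenyl-1,5,5-trimethyl-7-oxabicyclo[4.1.0]heptan-3-ol | C=C[C@@]12O[C@]1(C)C[C@@H](O)CC2(C)C | intermediate
8 | (1R,3S,6S)-6-(2-hydroxyethyl)-1,5,5-trimethyl-7-oxabicyclo[4.1.0]heptan-3-ol | OCC[C@@]12O[C@]1(C)C[C@@H](O)CC2(C)C | intermediate
9 | 2-[(1S,4S,6R)-4-hydroxy-2,2,6-trimethyl-7-oxabicyclo[4.1.0]heptan-1-yl]acetaldehyde | O=CC[C@@]12O[C@]1(C)C[C@@H](O)CC2(C)C | intermediate
10 | (R)-α-ionone, (3E)-4-[(1R)-2,6,6-trimethylcyclohex-2-en-1-yl]but-3-en-2-one | CC1=CCCC(C)(C)[C@H]1/C=C/C(C)=O | starting material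
11 | triethyl phosphonoacetate | CCOC(=O)CP(=O)(OCC)OCC | starting material
12 | ethyl (2E,4E)-3-methyl-5-[(1R)-2,6,6-trimethylcyclohex-2-en-1-yl]penta-2,4-dienoate | CC1=CCCC(C)(C)[C@H]1/C=C/C(C)=C/C(=O)OCC | intermediate
13 | ethyl (2E,4E)-3-methyl-5-[(1R)-2,6,6-trimethyl-4-oxocyclohex-2-en-1-yl]penta-2,4-dienoate | CC1=CC(=O)CC(C)(C)[C@H]1/C=C/C(C)=C/C(=O)OCC | intermediate
14 | ethyl (2E,4E)-5-[(1R,4R)-4-hydroxy-2,6,6-trimethylcyclohex-2-en-1-yl]-3-methylpenta-2,4-dienoate | CC1=C[C@H](O)CC(C)(C)[C@H]1/C=C/C(C)=C/C(=O)OCC | intermediate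
15 | (2E,4E)-5-[(1R,4R)-4-hydroxy-2,6,6-trimethylcyclohex-2-en-1-yl]-3-methylpenta-2,4-dien-1-ol | CC1=C[C@H](O)CC(C)(C)[C@H]1/C=C/C(C)=C/CO | intermediate
16 | [(2E,4E)-5-[(1R,4R)-4-hydroxy-2,6,6-trimethylcyclohex-2-en-1-yl]-3-methylpenta-2,4-dien-1-yl]triphenylphosphonium bromide | CC1=C[C@H](O)CC(C)(C)[C@H]1/C=C/C(C)=C/C[P+](c2ccccc2)(c2ccccc2)c2ccccc2.[Br-] | intermediate
17 | (2E,4E,6E)-2,7-dimethylocta-2,4,6-trienedial | O=C/C(C)=C/C=C/C=C(C)/C=O | starting material
18 | (but-2-yn-1-yl)triphenylphosphonium bromide | CC#CC[P+](c1ccccc1)(c1ccccc1)c1ccccc1.[Br-] | starting material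
19 | (2E,4E,6E,8E)-2,7-dimethyldodeca-2,4,6,8-tetraen-10-ynal | O=C/C(C)=C/C=C/C=C(C)/C=C/C#CC | intermediate
20 | (1R,4R)-3,5,5-trimethyl-4-[(1E,3E,5E,7E,9E,11E,13E)-3,7,12-trimethylheptadeca-1,3,5,7,9,11,13-heptaen-15-yn-1-yl]cyclohex-2-en-1-ol | CC1=C[C@H](O)CC(C)(C)[C@H]1/C=C/C(C)=C/C=C/C(C)=C/C=C/C=C(C)/C=C/C#CC | intermediate
21 | alkenylzirconocene chloride from 20, Zr on C9, 9E (not isolated; ring OH drawn free, held as metal alkoxide in the flask) | CC1=C[C@H](O)CC(C)(C)[C@H]1/C=C/C(C)=C/C=C/C(C)=C/C=C/C=C(C)/C=C/C=C(\C)[Zr](Cl)(C2C=CC=C2)C2C=CC=C2 | intermediate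
22 | alkenyl(methyl)zinc from 21, Zn on C9, 9E (not isolated; ring OH drawn free) | CC1=C[C@H](O)CC(C)(C)[C@H]1/C=C/C(C)=C/C=C/C(C)=C/C=C/C=C(C)/C=C/C=C(\C)[Zn]C | intermediate
23 | (3S,5R,6S,3'R,6'R)-5,6-epoxy-5,6,7,8-tetrahydro-β,ε-carotene-3,8,3'-triol (C8 epimers) | CC1=C[C@H](O)CC(C)(C)[C@H]1/C=C/C(C)=C/C=C/C(C)=C/C=C/C=C(C)/C=C/C=C(\C)C(O)C[C@@]12O[C@]1(C)C[C@@H](O)CC2(C)C | intermediate
24 | (3S,5R,6S,3'R,6'R)-5,6-epoxy-3,3'-dihydroxy-5,6,7,8-tetrahydro-β,ε-caroten-8-one | CC1=C[C@H](O)CC(C)(C)[C@H]1/C=C/C(C)=C/C=C/C(C)=C/C=C/C=C(C)/C=C/C=C(\C)C(=O)C[C@@]12O[C@]1(C)C[C@@H](O)CC2(C)C | target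

## Step count and risks

Total step count: 15. Longest linear sequence: 8 steps (steps 1–6, 14, 15; equally steps 7–11, 13, 14, 15).

**Step 3 (one-pot ring closure / epoxidation).** The enal 5 may lose water to a safranal-type dienal, or the hydroperoxide may add with poor facial control. The fallback sets out from 4 and comes back at 6. Lactol 4 is cyclised with pyrrolidinium acetate alone and the enal 5 is isolated. Luche reduction (NaBH4, CeCl3) gives the allylic diol (1R)-4-(hydroxymethyl)-3,5,5-trimethylcyclohex-3-en-1-ol F1. A Sharpless asymmetric epoxidation (Ti(OiPr)4, D-(−)-diethyl tartrate, t-BuOOH, −20 °C) then sets the oxirane face by reagent control and gives (1R,3S,6R)-6-(hydroxymethyl)-1,5,5-trimethyl-7-oxabicyclo[4.1.0]heptan-3-ol F2. TEMPO/PhI(OAc)2 oxidation of its primary alcohol returns the route to 6.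

**Step 11 (phosphonium salt in the presence of the acid-labile ring allylic alcohol).** The ring alcohol may be substituted or eliminated under PPh3·HBr. The fallback reverses the polarity of the C11'=C12' coupling; it sets out from 15 (and 19) and comes back at 20. MnO2 oxidises only the primary dienylic alcohol of 15 to give (2E,4E)-5-[(1R,4R)-4-hydroxy-2,6,6-trimethylcyclohex-2-en-1-yl]-3-methylpenta-2,4-dienal F3. Ynenal 19 is reduced with NaBH4 to (2E,4E,6E,8E)-2,7-dimethyldodeca-2,4,6,8-tetraen-10-yn-1-ol F4. F4 has no sensitive ring alcohol and is converted with PPh3·HBr into [(2E,4E,6E,8E)-2,7-dimethyldodeca-2,4,6,8-tetraen-10-yn-1-yl]triphenylphosphonium bromide F5. A Wittig reaction of F5 with F3 (NaOMe, then catalytic I2) gives 20.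

**Step 14 (hydrozirconation / zinc transfer on the polyenyne with free hydroxyls).** Imperfect regiocontrol or poor alkenyl transfer would waste both fragments. The fallback sets out from 20 (with 9) and comes back at 23. Hydrozirconation of 20 is quenched with iodine to give the isolable vinyl iodide (1R,4R)-4-[(1E,3E,5E,7E,9E,11E,13E,15E)-16-iodo-3,7,12-trimethylheptadeca-1,3,5,7,9,11,13,15-octaen-1-yl]-3,5,5-trimethylcyclohex-2-en-1-ol F6, which is purified from any regioisomer. A Nozaki–Hiyama–Kishi coupling of F6 with 9 (CrCl2, cat. NiCl2, DMSO/THF, 23 °C) tolerates the free hydroxyls and the enolisable epoxy aldehyde, and gives 23.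

## Further compounds

F1 | step 3 | (1R)-4-(hydroxymethyl)-3,5,5-trimethylcyclohex-3-en-1-ol | OCC1=C(C)C[C@@H](O)CC1(C)C
F2 | step 3 | (1R,3S,6R)-6-(hydroxymethyl)-1,5,5-trimethyl-7-oxabicyclo[4.1.0]heptan-3-ol | OC[C@@]12O[C@]1(C)C[C@@H](O)CC2(C)C
F3 | step 11 | (2E,4E)-5-[(1R,4R)-4-hydroxy-2,6,6-trimethylcyclohex-2-en-1-yl]-3-methylpenta-2,4-dienal | CC1=C[C@H](O)CC(C)(C)[C@H]1/C=C/C(C)=C/C=O
F4 | step 11 | (2E,4E,6E,8E)-2,7-dimethyldodeca-2,4,6,8-tetraen-10-yn-1-ol | OC/C(C)=C/C=C/C=C(C)/C=C/C#CC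
F5 | step 11 | [(2E,4E,6E,8E)-2,7-dimethyldodeca-2,4,6,8-tetraen-10-yn-1-yl]triphenylphosphonium bromide | [Br-].c1ccccc1[P+](c1ccccc1)(c1ccccc1)C/C(C)=C/C=C/C=C(C)/C=C/C#CC
F6 | step 14 | (1R,4R)-4-[(1E,3E,5E,7E,9E,11E,13E,15E)-16-iodo-3,7,12-trimethylheptadeca-1,3,5,7,9,11,13,15-octaen-1-yl]-3,5,5-trimethylcyclohex-2-en-1-ol | CC1=C[C@H](O)CC(C)(C)[C@H]1/C=C/C(C)=C/C=C/C(C)=C/C=C/C=C(C)/C=C/C=C(\C)I
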